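Remark (assumption): locants C1–C13 follow the carbocycle numbering (C1 CH2, C2 =CH, C3 =C–O, C4 C(OH)CH3, C5 CH2, C6 CH–O, C7/C8/C11/C12 butenolide β/γ/α/carbonyl carbons, C9 exocyclic =CH, C10 O–C–CH3, C13 CH2–O). The three starting materials are taken as purchasable, the two chiral ones as single enantiomers.

## Analysis of the target

The target is a C15 tricycle. A ten-membered carbocycle (C1–C10) is bridged from C3 to C10 by an ether oxygen, so that C10–C1–C2=C3–O is a 2,3-dihydrofuran. The carbocycle is fused across C7–C8 to a butenolide (C7, C8, O, C12, C11) whose γ-carbon C8 carries the exocyclic C8=C9 double bond.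

There are three stereocentres, all S. Quaternary C4 (tertiary alcohol, methyl) and secondary C6 (acetoxy) are 1,3-anti along the C3–C7 chain. Quaternary C10 (ether oxygen, methyl) lies across the ring, separated from both by sp2 carbons or a single CH2, so no stereochemical relay between C10 and the C4/C6 pair can be relied on. The C8=C9 bond holds the ring carbons C7 and C10 cis (E by the CIP rules, because the lactone oxygen outranks C7).

The sensitive groups are the trisubstituted enol ether next to a free tertiary alcohol (acid), the γ-ylidene butenolide, which is an enol lactone and an extended acceptor (nucleophiles, strong base), and two allylic acetates. The C13 acetate sits β to the butenolide α-carbon C11 and is a leaving group whenever C11 carries negative charge.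

The difficulty is to close a medium ring that holds five sp2 carbons and two quaternary stereocentres without acid and with only brief exposure to base. The strategy rests on one feature: C9 is bonded to quaternary C10, so a C9 aldehyde cannot enolise, and C8 is the γ-carbon of a butenolide whose α-carbon is blocked. C8=C9 is therefore the dehydrated vinylogous aldol between these two carbons. Because the dihydrofuran already ties C3 to C10, the chain that must fold is short and stiff.

## Retrosynthetic reasoning

**Acetates last.** Target 32 is traced to triol 31 and this to tris-silyl ether 30. The tertiary C4 hydroxyl does not acylate under mild conditions, so the two acetates can be placed selectively at the end. Carrying them earlier is unsafe: an acyloxy group on C13 is β to C11 and would be expelled from the electron-rich furan 27 or from the dienolate derived from mesylate 29. Silyl ethers are poor leaving groups and are taken off together in one operation.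

**C8=C9 double bond.** Alkene 30 is traced to aldol 28 through mesylate 29. The C8 hydrogen is the acidic γ-hydrogen of a butenolide, so elimination runs through the dienolate and needs no acid. Both carbinol centres of 28 vanish, which removes any need to control them.

**C8–C9 bond, the ring closure.** Aldol 28 is cut between C8 and C9 to give siloxyfuran aldehyde 27. The cut is made here because it is the only ring bond whose two ends are naturally a nucleophile (the γ-carbon of a silyl dienol ether) and a non-enolisable electrophile. The forward reaction must deliver γ-regioselectivity and win against intermolecular addition.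

**Siloxyfuran and C13.** Compound 27 comes from hydroxymethyl butenolide 26 by silylation of both the alcohol and the lactone. Compound 26 comes from bromobutenolide 25 by a Stille hydroxymethylation at C11, and 25 from 24 by direct oxidation of the primary C9 silyl ether. The aldehyde is unveiled before C13 is introduced so that no free C13 alcohol is ever exposed to an oxidant.

**Butenolide regiochemistry.** Butenolide 24 is traced to bromofuran 21 through lithiofuran 22 and boronate 23. The bromine on C11 serves twice: it directs deprotonation to the neighbouring C12, which fixes the carbonyl position, and it is the handle for C13.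

**C6–C7 bond and the C6 stereocentre.** Silyl ether 21 comes from alcohol 20, which comes from ketone 19 by a CBS reduction. Ketone 19 comes from carbinol mixture 18, made by adding lithiofuran 17 (from 3,4-dibromofuran 16) to aldehyde 15. Substrate control from the β-quaternary C4 centre is not predictable, so the centre is set by reagent control on the ketone.

**Dihydrofuran.** Aldehyde 15 goes back through alcohol 14 and pivalate 13 to homopropargylic alcohol 12. The C10–O–C3 ether bond is cut, which corresponds to a 5-endo-dig cycloisomerisation in the forward sense. Ring size allows only attack at C3, and the double bond cannot migrate because C4 and C10 are quaternary.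

**C1–C2 bond and the two quaternary centres.** Alcohol 12 is cut between C1 and C2 into acetylide 11 (from alkyne 8) and epoxide 10. Attack at the unsubstituted epoxide carbon leaves both quaternary stereocentres untouched. Epoxide 10 is the silyl ether of (R)-2-methylglycidol 9 and supplies C9, C10, C1 and the ring oxygen. Alkyne 8 comes from (S)-citramalic acid 1 through dioxolanone 2, alcohol 3, lactone 4, silyl ether 5, lactol 6 and alkynol 7. This chain supplies C3–C6, and C2 is added in the Ohira–Bestmann homologation.

## Alternatives that were turned down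

**Alternative 1:** The disconnection is the C2=C3 enol ether bond, opened into an ester carbonyl at C3 and an allyl group on C10, the two halves being joined as an ester of the C10 tertiary alcohol. In the forward step a stoichiometric low-valent titanium reagent turns the allyl terminus into an alkylidene at C2, which olefinates the ester carbonyl and closes the ring. The product is the 2,2,5-trisubstituted dihydrofuran A1, with a p-methoxybenzyl ether at C9 and a silyl ether at C6.

- For it: the conditions are basic and acid-free, the double bond position is unambiguous, and the union is an esterification. On the enol ether alone it is as strong as the cycloisomerisation used here. It is arguably stronger in that it needs no π-acid attack on a carbon flanked by a quaternary centre.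
- Against it: the ester links a tertiary alcohol to an α-quaternary, α-silyloxy acid and is very hindered to make. The titanium reagent is used in large excess. The benzylic ether at C9 would later have to be removed oxidatively beside an electron-rich enol ether.
- Comparison: A1 is only the counterpart of 13, so the key step spends the strategic effort on a five-membered ring and leaves the ten-membered ring unsolved. The chosen route reaches 13 in the same number of operations with a catalytic metal and places its one risky step on the macrocycle.

**Alternative 2:** No ring bond of the target is cut. Instead C3 and C8 are joined retrosynthetically, giving a butenolide-fused cis-decalin with an alkoxide at C3 and a sulfonate at C9. In the forward step the alkoxide pushes, the C3–C8 ring-fusion bond breaks and the antiperiplanar leaving group departs. Ketone A2 appears with C3=O and C8=C9 in one concerted event.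

- For it: the medium ring arises by ring expansion, so there is no entropic penalty, no dilution and no oligomerisation. The alkene geometry is fixed stereospecifically by the equatorial leaving group. On both points this is clearly stronger than the aldol closure chosen here.
- Against it: the decalin needs three further stereocentres (C3, C8, C9), two of them fully substituted ring-fusion carbons, which are built only to be destroyed. Their construction is long and linear. After A2 the C10 oxygen must be freed selectively and condensed with the C3 ketone to the enol ether by acid-mediated cyclodehydration, on a molecule that already holds the ylidene lactone.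
- Comparison: the chosen strategy accepts the entropic risk in exchange for convergence. Only the three stereocentres of the target are ever made, and the enol ether is installed early under neutral catalysis.

**Alternative 3:** The disconnection is a functional-group interconversion. The butenolide is traced to a furan fused to the macrocycle (α-carbons C8 and C12), with the enol ether masked as a C3 methyl ketal. In the forward step singlet oxygen adds across C8 and C12, and base removes the only hydrogen on the endoperoxide carbons (at C12). The resulting Kornblum–DeLaMare-type fragmentation gives the 5-hydroxybutenolide A3 with the carbonyl at C12 and a hemiketal hydroxyl at C8.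

- For it: the lactone regiochemistry is dictated by the substitution pattern. The furan is a robust aromatic to carry through ring assembly. Both acetates can already be in place because no dienolate is formed, and the masked enol ether is inert to singlet oxygen. On butenolide regiocontrol it is simpler than the bromine-directed metalation used here, and it avoids the sensitive siloxyfuran.
- Against it: the step forms no skeletal bond and no ring, so the furan-containing macrocycle needs a separate closure with the same entropic problem. After A3 two eliminations remain (water across C8–C9, methanol across C2–C3), both acid-promoted beside a free tertiary alcohol and two allylic acetates. An extra stereocentre at C3 must also be carried.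
- Comparison: the chosen strategy uses the butenolide's own nucleophilicity to close the ring and reaches ring and oxidation level in one operation. The price is silyl protection at C6 and C13 and two more final steps.

Key step: step 20

## Route

Step 1
Reactants: 1 (S)-citramalic acid
Product: 2 2-[(4S)-2,2,4-trimethyl-5-oxo-1,3-dioxolan-4-yl]acetic acid
Conditions: 2,2-dimethoxypropane, p-TsOH·H2O (cat.), CH2Cl2, rt
Reagents that add atoms: 2,2-dimethoxypropane, COC(C)(C)OC
Why: Acid-catalysed acetalisation engages the α-hydroxy acid as the five-membered dioxolanone and leaves the β-carboxyl group free; no bond to the quaternary centre changes, so the S configuration of 1 is kept.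

Step 2
Reactants: 2 dioxolanone acid
Product: 4 (3S)-3-hydroxy-3-methyloxolan-2-one, via hydroxyethyl dioxolanone 3 (not isolated)
Conditions: BH3·SMe2, THF, 0 °C → rt; MeOH; then p-TsOH·H2O (cat.), CH2Cl2, rt
Reagents that add atoms: none
Why: Borane reduces a free carboxylic acid far faster than the ester-type dioxolanone carbonyl (chemoselective acid reduction); acid then lets the new primary alcohol translactonise onto the acetal ester with loss of acetone, giving the γ-lactone without touching the stereocentre.

Step 3
Reactants: 4 hydroxy lactone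
Product: 5 (3S)-3-methyl-3-[(triethylsilyl)oxy]oxolan-2-one
Conditions: Et3SiOTf, 2,6-lutidine, CH2Cl2, 0 °C
Reagents that add atoms: triethylsilyl trifluoromethanesulfonate, CC[Si](CC)(CC)OS(=O)(=O)C(F)(F)F
Why: Silyl triflate with lutidine is the standard silylation of a hindered tertiary alcohol; the triethylsilyl ether masks the C4 oxygen through all organometallic steps and can be removed at the end under buffered fluoride conditions.

Step 4
Reactants: 5 silyloxy lactone
Product: 6 (3S)-3-methyl-3-[(triethylsilyl)oxy]oxolan-2-ol (anomer mixture)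
Conditions: i-Bu2AlH, CH2Cl2, −78 °C; aq. potassium sodium tartrate
Reagents that add atoms: none
Why: Partial reduction of a γ-lactone to the lactol stops at the tetrahedral aluminate at −78 °C; the α-carbon is quaternary, so epimerisation is impossible.

Step 5
Reactants: 6 lactol
Product: 7 (3S)-3-methyl-3-[(triethylsilyl)oxy]pent-4-yn-1-ol
Conditions: dimethyl (1-diazo-2-oxopropyl)phosphonate, K2CO3, MeOH, 0 °C → rt
Reagents that add atoms: dimethyl (1-diazo-2-oxopropyl)phosphonate, COP(=O)(OC)C(=[N+]=[N-])C(C)=O
Why: Ohira–Bestmann homologation: the open hydroxy aldehyde form of the lactol is trapped by the diazomethylphosphonate anion generated in the flask and the alkylidene carbene rearranges by hydride shift to the terminal alkyne; the added carbon is C2 and the non-enolisable neighbouring centre keeps its configuration.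

Step 6
Reactants: 7 alkynol
Product: 8 (3S)-3-methyl-3-[(triethylsilyl)oxy]pent-4-yn-1-yl 2,2-dimethylpropanoate
Conditions: t-BuCOCl, pyridine, DMAP (cat.), CH2Cl2, 0 °C → rt
Reagents that add atoms: pivaloyl chloride, CC(C)(C)C(Cl)=O
Why: Acylation of the primary alcohol; the pivalate is hindered and has no α-hydrogen, so it survives acetylide formation at −78 °C and the gold step, and it is later removed reductively, orthogonal to both triethylsilyl ethers.

Step 7
Reactants: 9 (R)-2-methylglycidol
Product: 10 triethyl{[(2S)-2-methyloxiran-2-yl]methoxy}silane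
Conditions: Et3SiCl, imidazole, CH2Cl2, 0 °C
Reagents that add atoms: chlorotriethylsilane, CC[Si](CC)(CC)Cl
Why: Silylation of the primary alcohol under mildly basic conditions leaves the epoxide intact; no bond to the stereocentre changes, and the descriptor becomes S only because CH2OSi now outranks the ring CH2.

Step 8
Reactants: 8 pivalate alkyne; 10 silyl glycidyl ether
Product: 12 (3S,7S)-7-hydroxy-3,7-dimethyl-3,8-bis[(triethylsilyl)oxy]oct-4-yn-1-yl 2,2-dimethylpropanoate, via lithium acetylide 11 (not isolated)
Conditions: 8, n-BuLi, THF, −78 °C; BF3·OEt2; then 10, −78 °C; aq. NaHCO3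
Reagents that add atoms: n-butyllithium, [Li]CCCC (lithium in intermediate 11 only)
Why: BF3-promoted opening of a terminal epoxide by a lithium acetylide proceeds by SN2 attack at the unsubstituted CH2 (C1), so the C1–C2 bond forms without touching either quaternary stereocentre; at −78 °C the pivalate and the silyl ethers are not attacked.

Step 9
Reactants: 12 homopropargylic alcohol
Product: 13 (3S)-3-[(5S)-5-methyl-5-{[(triethylsilyl)oxy]methyl}-4,5-dihydrofuran-2-yl]-3-[(triethylsilyl)oxy]butyl 2,2-dimethylpropanoate
Conditions: Au(NTf2)(PPh3) (3 mol%), 4 Å MS, THF, rt; Et3N quench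
Reagents that add atoms: none
Why: Monovalent gold activates the alkyne for anti attack of the tertiary C10 hydroxyl on C3 and protodeauration gives the enol ether (5-endo-dig cycloisomerisation of a 3-alkyn-1-ol, a known route to 2,3-dihydrofurans); attack at C2 would need a four-membered ring, and the double bond cannot move because C4 and C10 are quaternary.

Step 10
Reactants: 13 dihydrofuran pivalate
Product: 14 (3S)-3-[(5S)-5-methyl-5-{[(triethylsilyl)oxy]methyl}-4,5-dihydrofuran-2-yl]-3-[(triethylsilyl)oxy]butan-1-ol
Conditions: i-Bu2AlH, CH2Cl2, −78 °C; aq. potassium sodium tartrate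
Reagents that add atoms: none
Why: Reductive cleavage of the pivalate frees the C6 alcohol under non-acidic, fluoride-free conditions that leave the enol ether and both silyl ethers intact.

Step 11
Reactants: 14 primary alcohol
Product: 15 (3S)-3-[(5S)-5-methyl-5-{[(triethylsilyl)oxy]methyl}-4,5-dihydrofuran-2-yl]-3-[(triethylsilyl)oxy]butanal
Conditions: Dess–Martin periodinane, pyridine, CH2Cl2, 0 °C → rt
Reagents that add atoms: none
Why: Dess–Martin oxidation of a primary alcohol buffered with pyridine is essentially neutral, so the enol ether is not hydrolysed and the β-silyloxy group is not eliminated.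

Step 12
Reactants: 15 aldehyde; 16 3,4-dibromofuran
Product: 18 (1RS,3S)-1-(4-bromofuran-3-yl)-3-[(5S)-5-methyl-5-{[(triethylsilyl)oxy]methyl}-4,5-dihydrofuran-2-yl]-3-[(triethylsilyl)oxy]butan-1-ol, via 4-bromo-3-lithiofuran 17 (not isolated)
Conditions: 16, n-BuLi, Et2O, −78 °C; then 15, −78 °C; aq. NH4Cl
Reagents that add atoms: n-butyllithium, [Li]CCCC (lithium in intermediate 17 only)
Why: Single bromine–lithium exchange on 3,4-dibromofuran at −78 °C gives the 3-lithiofuran, which adds to the aldehyde faster than it deprotonates it (1,2-addition of an aryllithium) and forms the C6–C7 bond; C6 is not controlled here and is corrected in steps 13 and 14.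

Step 13
Reactants: 18 furyl carbinol mixture
Product: 19 (3S)-1-(4-bromofuran-3-yl)-3-[(5S)-5-methyl-5-{[(triethylsilyl)oxy]methyl}-4,5-dihydrofuran-2-yl]-3-[(triethylsilyl)oxy]butan-1-one
Conditions: MnO2, CH2Cl2, rt
Reagents that add atoms: none
Why: MnO2 oxidises the furylic (benzylic-type) carbinol to the ketone under neutral heterogeneous conditions and so erases the uncontrolled C6 centre without base that could eliminate the β-silyloxy group.

Step 14
Reactants: 19 furyl ketone
Product: 20 (1S,3S)-1-(4-bromofuran-3-yl)-3-[(5S)-5-methyl-5-{[(triethylsilyl)oxy]methyl}-4,5-dihydrofuran-2-yl]-3-[(triethylsilyl)oxy]butan-1-ol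
Conditions: (R)-2-methyl-CBS-oxazaborolidine, catecholborane, toluene, −78 °C
Reagents that add atoms: none
Why: CBS reduction of a heteroaryl alkyl ketone: the furyl group acts as the large and the CH2 group as the small substituent, so the (R)-catalyst should deliver hydride to the face that gives the (6S)-carbinol (the sense that turns acetophenone into (S)-1-phenylethanol), with reagent control overriding the remote C4 centre; catecholborane at −78 °C does not hydroborate the enol ether.

Step 15
Reactants: 20 (6S)-alcohol
Product: 21 3-bromo-4-{(1S,3S)-1-[(tert-butyldimethylsilyl)oxy]-3-[(5S)-5-methyl-5-{[(triethylsilyl)oxy]methyl}-4,5-dihydrofuran-2-yl]-3-[(triethylsilyl)oxy]butyl}furan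
Conditions: t-BuMe2SiOTf, 2,6-lutidine, CH2Cl2, −78 → 0 °C
Reagents that add atoms: tert-butyldimethylsilyl trifluoromethanesulfonate, CC(C)(C)[Si](C)(C)OS(=O)(=O)C(F)(F)F
Why: Silyl triflate silylation of the hindered secondary alcohol; the silyl ether withstands lithium amide, peroxide, Swern and Lewis acid conditions and, unlike an acetate, is not a leaving group in the later dienolate chemistry.

Step 16
Reactants: 21 bromofuran
Product: 24 3-bromo-4-{(1S,3S)-1-[(tert-butyldimethylsilyl)oxy]-3-[(5S)-5-methyl-5-{[(triethylsilyl)oxy]methyl}-4,5-dihydrofuran-2-yl]-3-[(triethylsilyl)oxy]butyl}furan-2(5H)-one, via C12 lithiofuran 22 (not isolated), via dimethyl boronate 23 (not isolated)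
Conditions: LiN(i-Pr)2, THF, −78 °C; B(OMe)3, −78 → 0 °C; 30% aq. H2O2, NaHCO3, 0 °C
Reagents that add atoms: lithium diisopropylamide, [Li]N(C(C)C)C(C)C (lithium in 22 only); trimethyl borate, COB(OC)OC (boron in 23 only); hydrogen peroxide, OO (the C12 oxygen of 24)
Why: Lithium amides deprotonate 3-bromofurans at the α-carbon next to the halogen (here C12) because of its inductive effect (directed metalation); borate trapping and peroxide oxidation (aryl boronate to phenol) give the 2-hydroxyfuran, which tautomerises to the conjugated 2(5H)-furanone, so the carbonyl sits on C12 and C8 becomes CH2. At −78 °C the lithiated bromofuran should not undergo halogen migration.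

Step 17
Reactants: 24 bromobutenolide
Product: 25 (2S)-5-{(2S,4S)-4-(4-bromo-5-oxo-2,5-dihydrofuran-3-yl)-4-[(tert-butyldimethylsilyl)oxy]-2-[(triethylsilyl)oxy]butan-2-yl}-2-methyl-2,3-dihydrofuran-2-carbaldehyde
Conditions: (COCl)2, DMSO, CH2Cl2, −78 → −40 °C; Et3N, −78 → 0 °C
Reagents that add atoms: none
Why: Under Swern conditions a primary triethylsilyl ether is converted directly into the aldehyde (attack of the chlorosulfonium ion on the ether oxygen, loss of the silyl chloride, ylide collapse), whereas tertiary triethylsilyl and tert-butyldimethylsilyl ethers do not react; the aldehyde sits on quaternary C10 and cannot epimerise.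

Step 18
Reactants: 25 bromobutenolide aldehyde
Product: 26 (2S)-5-{(2S,4S)-4-[(tert-butyldimethylsilyl)oxy]-4-[4-(hydroxymethyl)-5-oxo-2,5-dihydrofuran-3-yl]-2-[(triethylsilyl)oxy]butan-2-yl}-2-methyl-2,3-dihydrofuran-2-carbaldehyde
Conditions: Bu3SnCH2OH, Pd(PPh3)4 (10 mol%), 1,4-dioxane, 90 °C
Reagents that add atoms: (tributylstannyl)methanol, CCCC[Sn](CO)(CCCC)CCCC
Why: Stille coupling of the electron-poor α-bromo butenolide with the hydroxymethyl stannane under zerovalent palladium transfers CH2OH to C11 and so installs C13; the neutral conditions tolerate the aldehyde, the enol ether and the silyl ethers.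

Step 19
Reactants: 26 hydroxymethyl butenolide aldehyde
Product: 27 (2S)-5-{(2S,4S)-4-[(tert-butyldimethylsilyl)oxy]-2-[(triethylsilyl)oxy]-4-[5-[(triisopropylsilyl)oxy]-4-{[(triisopropylsilyl)oxy]methyl}furan-3-yl]butan-2-yl}-2-methyl-2,3-dihydrofuran-2-carbaldehyde
Conditions: i-Pr3SiOTf (2.5 equiv), Et3N, CH2Cl2, −78 → 0 °C
Reagents that add atoms: triisopropylsilyl trifluoromethanesulfonate, CC(C)[Si](OS(=O)(=O)C(F)(F)F)(C(C)C)C(C)C
Why: The silyl triflate caps the primary C13 alcohol and O-silylates the lactone carbonyl, after which triethylamine removes the ring γ-hydrogen on C8 to give the aromatic 2-siloxyfuran (soft enolisation of a butenolide); the aldehyde has no α-hydrogen, and the bulky silyl triflate with excess amine at low temperature is a poor promoter of aldol addition.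

Step 20 (key step)
Reactants: 27 siloxyfuran aldehyde
Product: 28 (4S,6S,10S)-9-hydroxy macrocyclic butenolide (4-O-triethylsilyl-6-O-tert-butyldimethylsilyl-13-O-triisopropylsilyl; C8/C9 epimer mixture)
Conditions: BF3·OEt2 (2 equiv), 2,6-di-tert-butyl-4-methylpyridine, CH2Cl2 (about 1 mM, slow addition of 27), −78 °C; aq. NaHCO3
Reagents that add atoms: none
Why: BF3 binds the aldehyde oxygen and the siloxyfuran attacks the activated carbonyl through C8, the terminus of its silyl dienol ether; fluoride transfer to silicon then releases the butenolide. This is an intramolecular vinylogous Mukaiyama aldol addition, and the closest known reactions are the addition of 2-siloxyfurans to aldehydes and its tethered versions that close common rings. The closure forms the C8–C9 bond and with it the ten-membered carbocycle in a 10-exo-trig mode (nine atoms when counted through the ether bridge). The new centres C8 and C9 are not controlled and need not be, because both become sp2 in step 21. The step needs γ- over α-regioselectivity, which the substituent on C11 and the intrinsic preference of siloxyfurans for their 5-position secure. It also needs ring closure to beat intermolecular addition, which high dilution with slow addition serves. The aldehyde is a pure acceptor because C10 is quaternary, and the dihydrofuran ring and the planar furan leave only the C4–C5, C5–C6, C6–C7 and C9–C10 bonds as rotors. The oxygens on C6 and C13 are silyl ethers that the electron-rich furan should not expel under the Lewis acid, and the hindered pyridine scavenges protic acid that would hydrolyse the enol ether.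

Step 21
Reactants: 28 macrocyclic aldol
Product: 30 (4S,6S,8E,10S)-4-O-triethylsilyl-6-O-tert-butyldimethylsilyl-13-O-triisopropylsilyl ylidene butenolide (tris-silyl ether of the bis-deacetyl target), via C9 mesylate 29 (not isolated)
Conditions: MsCl, Et3N, CH2Cl2, 0 °C; then DBU, 0 °C → rt
Reagents that add atoms: methanesulfonyl chloride, CS(Cl)(=O)=O (in intermediate 29 only)
Why: Mesylation followed by E1cB elimination: DBU removes the acidic C8 hydrogen to give the furanolate, which expels the mesylate and forms C8=C9 in conjugation with the butenolide. The bridged frame is expected to allow only the arrangement with C7 and C10 cis, which is the target geometry, and the silyl ether on C13 is too poor a leaving group to compete.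

Step 22
Reactants: 30 tris-silyl ether
Product: 31 (4S,6S,8E,10S)-4,6,13-triol (bis-deacetyl target)
Conditions: HF·pyridine, pyridine, THF, 0 °C → rt
Reagents that add atoms: none
Why: Buffered HF·pyridine cleaves the tertiary triethylsilyl, secondary tert-butyldimethylsilyl and primary triisopropylsilyl ethers (fluoride-mediated desilylation) at an acidity that the enol ether and the enol lactone should tolerate; no stereocentre is involved.

Step 23
Reactants: 31 triol
Product: 32 CNP0144020.1 (target)
Conditions: Ac2O, pyridine, DMAP (cat.), CH2Cl2, 0 °C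
Reagents that add atoms: acetic anhydride, CC(=O)OC(C)=O
Why: Chemoselective acylation: the primary C13 and secondary C6 hydroxyls are acetylated, while the hindered tertiary C4 hydroxyl does not react at 0 °C; this gives the target with its free tertiary alcohol.

## Compound list

1 | (2S)-2-hydroxy-2-methylbutanedioic acid, (S)-citramalic acid | OC(=O)[C@@](C)(O)CC(O)=O | starting material
2 | 2-[(4S)-2,2,4-trimethyl-5-oxo-1,3-dioxolan-4-yl]acetic acid | CC1(C)OC(=O)[C@](C)(CC(O)=O)O1 | intermediate
3 | (5S)-5-(2-hydroxyethyl)-2,2,5-trimethyl-1,3-dioxolan-4-one | CC1(C)OC(=O)[C@](C)(CCO)O1 | intermediate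
4 | (3S)-3-hydroxy-3-methyloxolan-2-one | C[C@]1(O)CCOC1=O | intermediate
5 | (3S)-3-methyl-3-[(triethylsilyl)oxy]oxolan-2-one | C[C@]1(O[Si](CC)(CC)CC)CCOC1=O | intermediate
6 | (3S)-3-methyl-3-[(triethylsilyl)oxy]oxolan-2-ol, anomer mixture | C[C@]1(O[Si](CC)(CC)CC)CCOC1O | intermediate
7 | (3S)-3-methyl-3-[(triethylsilyl)oxy]pent-4-yn-1-ol | C#C[C@@](C)(O[Si](CC)(CC)CC)CCO | intermediate
8 | (3S)-3-methyl-3-[(triethylsilyl)oxy]pent-4-yn-1-yl 2,2-dimethylpropanoate | C#C[C@@](C)(O[Si](CC)(CC)CC)CCOC(=O)C(C)(C)C | intermediate
9 | [(2R)-2-methyloxiran-2-yl]methanol, (R)-2-methylglycidol | OC[C@]1(C)CO1 | starting material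
10 | triethyl{[(2S)-2-methyloxiran-2-yl]methoxy}silane | CC[Si](CC)(CC)OC[C@]1(C)CO1 | intermediate
11 | [(3S)-5-(2,2-dimethylpropanoyloxy)-3-methyl-3-[(triethylsilyl)oxy]pent-1-yn-1-yl]lithium | [Li]C#C[C@@](C)(O[Si](CC)(CC)CC)CCOC(=O)C(C)(C)C | intermediate
12 | (3S,7S)-7-hydroxy-3,7-dimethyl-3,8-bis[(triethylsilyl)oxy]oct-4-yn-1-yl 2,2-dimethylpropanoate | CC[Si](CC)(CC)OC[C@@](C)(O)CC#C[C@@](C)(O[Si](CC)(CC)CC)CCOC(=O)C(C)(C)C | intermediate
13 | (3S)-3-[(5S)-5-methyl-5-{[(triethylsilyl)oxy]methyl}-4,5-dihydrofuran-2-yl]-3-[(triethylsilyl)oxy]butyl 2,2-dimethylpropanoate | CC[Si](CC)(CC)OC[C@]1(C)CC=C(O1)[C@@](C)(O[Si](CC)(CC)CC)CCOC(=O)C(C)(C)C | intermediate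
14 | (3S)-3-[(5S)-5-methyl-5-{[(triethylsilyl)oxy]methyl}-4,5-dihydrofuran-2-yl]-3-[(triethylsilyl)oxy]butan-1-ol | CC[Si](CC)(CC)OC[C@]1(C)CC=C(O1)[C@@](C)(O[Si](CC)(CC)CC)CCO | intermediate
15 | (3S)-3-[(5S)-5-methyl-5-{[(triethylsilyl)oxy]methyl}-4,5-dihydrofuran-2-yl]-3-[(triethylsilyl)oxy]butanal | CC[Si](CC)(CC)OC[C@]1(C)CC=C(O1)[C@@](C)(O[Si](CC)(CC)CC)CC=O | intermediate
16 | 3,4-dibromofuran | Brc1cocc1Br | starting material
17 | (4-bromofuran-3-yl)lithium | [Li]c1cocc1Br | intermediate
18 | (1RS,3S)-1-(4-bromofuran-3-yl)-3-[(5S)-5-methyl-5-{[(triethylsilyl)oxy]methyl}-4,5-dihydrofuran-2-yl]-3-[(triethylsilyl)oxy]butan-1-ol | CC[Si](CC)(CC)OC[C@]1(C)CC=C(O1)[C@@](C)(O[Si](CC)(CC)CC)CC(O)c1cocc1Br | intermediate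
19 | (3S)-1-(4-bromofuran-3-yl)-3-[(5S)-5-methyl-5-{[(triethylsilyl)oxy]methyl}-4,5-dihydrofuran-2-yl]-3-[(triethylsilyl)oxy]butan-1-one | CC[Si](CC)(CC)OC[C@]1(C)CC=C(O1)[C@@](C)(O[Si](CC)(CC)CC)CC(=O)c1cocc1Br | intermediate
20 | (1S,3S)-1-(4-bromofuran-3-yl)-3-[(5S)-5-methyl-5-{[(triethylsilyl)oxy]methyl}-4,5-dihydrofuran-2-yl]-3-[(triethylsilyl)oxy]butan-1-ol | CC[Si](CC)(CC)OC[C@]1(C)CC=C(O1)[C@@](C)(O[Si](CC)(CC)CC)C[C@H](O)c1cocc1Br | intermediate
21 | 3-bromo-4-{(1S,3S)-1-[(tert-butyldimethylsilyl)oxy]-3-[(5S)-5-methyl-5-{[(triethylsilyl)oxy]methyl}-4,5-dihydrofuran-2-yl]-3-[(triethylsilyl)oxy]butyl}furan | CC[Si](CC)(CC)OC[C@]1(C)CC=C(O1)[C@@](C)(O[Si](CC)(CC)CC)C[C@H](O[Si](C)(C)C(C)(C)C)c1cocc1Br | intermediate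
22 | (3-bromo-4-{(1S,3S)-1-[(tert-butyldimethylsilyl)oxy]-3-[(5S)-5-methyl-5-{[(triethylsilyl)oxy]methyl}-4,5-dihydrofuran-2-yl]-3-[(triethylsilyl)oxy]butyl}furan-2-yl)lithium | CC[Si](CC)(CC)OC[C@]1(C)CC=C(O1)[C@@](C)(O[Si](CC)(CC)CC)C[C@H](O[Si](C)(C)C(C)(C)C)c1coc([Li])c1Br | intermediate
23 | dimethyl (3-bromo-4-{(1S,3S)-1-[(tert-butyldimethylsilyl)oxy]-3-[(5S)-5-methyl-5-{[(triethylsilyl)oxy]methyl}-4,5-dihydrofuran-2-yl]-3-[(triethylsilyl)oxy]butyl}furan-2-yl)boronate | CC[Si](CC)(CC)OC[C@]1(C)CC=C(O1)[C@@](C)(O[Si](CC)(CC)CC)C[C@H](O[Si](C)(C)C(C)(C)C)c1coc(B(OC)OC)c1Br | intermediate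
24 | 3-bromo-4-{(1S,3S)-1-[(tert-butyldimethylsilyl)oxy]-3-[(5S)-5-methyl-5-{[(triethylsilyl)oxy]methyl}-4,5-dihydrofuran-2-yl]-3-[(triethylsilyl)oxy]butyl}furan-2(5H)-one | CC[Si](CC)(CC)OC[C@]1(C)CC=C(O1)[C@@](C)(O[Si](CC)(CC)CC)C[C@H](O[Si](C)(C)C(C)(C)C)C1=C(Br)C(=O)OC1 | intermediate
25 | (2S)-5-{(2S,4S)-4-(4-bromo-5-oxo-2,5-dihydrofuran-3-yl)-4-[(tert-butyldimethylsilyl)oxy]-2-[(triethylsilyl)oxy]butan-2-yl}-2-methyl-2,3-dihydrofuran-2-carbaldehyde | O=C[C@]1(C)CC=C(O1)[C@@](C)(O[Si](CC)(CC)CC)C[C@H](O[Si](C)(C)C(C)(C)C)C1=C(Br)C(=O)OC1 | intermediate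
26 | (2S)-5-{(2S,4S)-4-[(tert-butyldimethylsilyl)oxy]-4-[4-(hydroxymethyl)-5-oxo-2,5-dihydrofuran-3-yl]-2-[(triethylsilyl)oxy]butan-2-yl}-2-methyl-2,3-dihydrofuran-2-carbaldehyde | O=C[C@]1(C)CC=C(O1)[C@@](C)(O[Si](CC)(CC)CC)C[C@H](O[Si](C)(C)C(C)(C)C)C1=C(CO)C(=O)OC1 | intermediate
27 | (2S)-5-{(2S,4S)-4-[(tert-butyldimethylsilyl)oxy]-2-[(triethylsilyl)oxy]-4-[5-[(triisopropylsilyl)oxy]-4-{[(triisopropylsilyl)oxy]methyl}furan-3-yl]butan-2-yl}-2-methyl-2,3-dihydrofuran-2-carbaldehyde, the key-step precursor | O=C[C@]1(C)CC=C(O1)[C@@](C)(O[Si](CC)(CC)CC)C[C@H](O[Si](C)(C)C(C)(C)C)c1coc(O[Si](C(C)C)(C(C)C)C(C)C)c1CO[Si](C(C)C)(C(C)C)C(C)C | intermediate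
28 | macrocyclic aldol: target skeleton with a C8–C9 single bond and 9-hydroxy group (C8 and C9 epimers), 4-O-triethylsilyl, 6-O-tert-butyldimethylsilyl, 13-O-triisopropylsilyl, (4S,6S,10S) | CC(C)[Si](C(C)C)(C(C)C)OCC1=C2C(C(O)[C@]3(C)CC=C(O3)[C@@](C)(O[Si](CC)(CC)CC)C[C@@H]2O[Si](C)(C)C(C)(C)C)OC1=O | intermediate
29 | C9 methanesulfonate of 28 | CC(C)[Si](C(C)C)(C(C)C)OCC1=C2C(C(OS(C)(=O)=O)[C@]3(C)CC=C(O3)[C@@](C)(O[Si](CC)(CC)CC)C[C@@H]2O[Si](C)(C)C(C)(C)C)OC1=O | intermediate
30 | (4S,6S,8E,10S)-ylidene butenolide with C7 and C10 cis on C8=C9, 4-O-triethylsilyl, 6-O-tert-butyldimethylsilyl, 13-O-triisopropylsilyl | CC(C)[Si](C(C)C)(C(C)C)OCC1=C2/C(=C\[C@]3(C)CC=C(O3)[C@@](C)(O[Si](CC)(CC)CC)C[C@@H]2O[Si](C)(C)C(C)(C)C)OC1=O | intermediate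
31 | (4S,6S,8E,10S)-4,6,13-triol, the bis-deacetyl target | OCC1=C2/C(=C\[C@]3(C)CC=C(O3)[C@@](C)(O)C[C@@H]2O)OC1=O | intermediate
32 | CNP0144020.1, the (4S,6S,8E,10S)-6,13-diacetate with free C4 hydroxyl | CC(=O)OCC1=C2/C(=C\[C@]3(C)CC=C(O3)[C@@](C)(O)C[C@@H]2OC(C)=O)OC1=O | target

## Step count and least certain steps

Total: 23 steps. Longest linear sequence: 22 steps (steps 1–6 and 8–23 from (S)-citramalic acid). Step 7 is a one-step branch from (R)-2-methylglycidol, and 3,4-dibromofuran enters directly in step 12.

**Step 20 (key step).** The most likely failure is oligomerisation by intermolecular aldol addition, or simple protodesilylation back to the butenolide. Closing a ten-membered carbocycle (nine-membered through the ether bridge) costs entropy and transannular strain. The Lewis acid may also ionise the enol ether. Fallback: a reductive Reformatsky-type closure. From siloxyfuran 27, N-bromosuccinimide in THF at −78 °C should give the γ-bromobutenolide aldehyde F1. Samarium diiodide (SmI2) in THF at −78 °C under high dilution then generates a samarium dienolate that is bound to the aldehyde oxygen and adds through C8. This should give aldol 28, where the route is rejoined.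

**Step 9.** The cycloisomerisation may be slow or stall, because the attacked alkyne carbon C3 is flanked by the quaternary, inductively withdrawing C4. Adventitious acid could then add a nucleophile to the product enol ether. Fallback: iodocyclisation of 12 (I2, NaHCO3, MeCN, 0 °C) to the 3-iodo-4,5-dihydrofuran F2. Palladium-catalysed hydrodeiodination (Pd(PPh3)4, Bu3SnH) then returns to 13.

**Step 16.** Deprotonation may not be fully regioselective, the halogen may migrate in the lithiated bromofuran if the temperature rises, and the lactone may open or over-oxidise in the peroxide step. Fallback: C–H borylation of 21 with [Ir(OMe)(cod)]2, 4,4′-di-tert-butyl-2,2′-bipyridine and B2pin2. Boron should go to the less hindered α-carbon C12 and give the pinacol boronate F3. The same peroxide oxidation returns to 24.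

**Step 17.** The neopentyl primary silyl ether may react sluggishly with the chlorosulfonium species, while the enol ether is attacked by it or the tertiary silyl ether is lost on warming. Fallback: selective desilylation of 24 with pyridine-buffered HF·pyridine at −20 → 0 °C to the C9 alcohol F4. Dess–Martin oxidation with pyridine then returns to 25.

**Step 21.** Mesylation of the hindered C9 carbinol may be slow, so that DBU meets free aldol and triggers retro-aldol ring opening. Prolonged base could also epimerise C6 through vinylogous enolisation or give the wrong alkene geometry. Fallback: treat 28 with the Burgess reagent in toluene at 50 °C. This forms the C9 (methoxycarbonyl)sulfamate F5, which loses the sulfamate by intramolecular syn-elimination without a free dienolate and returns to 30.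

## Further compounds

F1 | step 20 | (2S)-5-{(2S,4S)-4-(2-bromo-5-oxo-4-{[(triisopropylsilyl)oxy]methyl}-2,5-dihydrofuran-3-yl)-4-[(tert-butyldimethylsilyl)oxy]-2-[(triethylsilyl)oxy]butan-2-yl}-2-methyl-2,3-dihydrofuran-2-carbaldehyde, C8 epimers | O=C[C@]1(C)CC=C(O1)[C@@](C)(O[Si](CC)(CC)CC)C[C@H](O[Si](C)(C)C(C)(C)C)C1=C(CO[Si](C(C)C)(C(C)C)C(C)C)C(=O)OC1Br
F2 | step 9 | (3S)-3-[(5S)-3-iodo-5-methyl-5-{[(triethylsilyl)oxy]methyl}-4,5-dihydrofuran-2-yl]-3-[(triethylsilyl)oxy]butyl 2,2-dimethylpropanoate | CC[Si](CC)(CC)OC[C@]1(C)CC(I)=C(O1)[C@@](C)(O[Si](CC)(CC)CC)CCOC(=O)C(C)(C)C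
F3 | step 16 | 2-(3-bromo-4-{(1S,3S)-1-[(tert-butyldimethylsilyl)oxy]-3-[(5S)-5-methyl-5-{[(triethylsilyl)oxy]methyl}-4,5-dihydrofuran-2-yl]-3-[(triethylsilyl)oxy]butyl}furan-2-yl)-4,4,5,5-tetramethyl-1,3,2-dioxaborolane | CC[Si](CC)(CC)OC[C@]1(C)CC=C(O1)[C@@](C)(O[Si](CC)(CC)CC)C[C@H](O[Si](C)(C)C(C)(C)C)c1coc(B2OC(C)(C)C(C)(C)O2)c1Br
F4 | step 17 | 3-bromo-4-{(1S,3S)-1-[(tert-butyldimethylsilyl)oxy]-3-[(5S)-5-(hydroxymethyl)-5-methyl-4,5-dihydrofuran-2-yl]-3-[(triethylsilyl)oxy]butyl}furan-2(5H)-one | OC[C@]1(C)CC=C(O1)[C@@](C)(O[Si](CC)(CC)CC)C[C@H](O[Si](C)(C)C(C)(C)C)C1=C(Br)C(=O)OC1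
F5 | step 21 | C9 (methoxycarbonyl)sulfamate of 28, triethylammonium salt | CC(C)[Si](C(C)C)(C(C)C)OCC1=C2C(C(OS(=O)(=O)[N-]C(=O)OC)[C@]3(C)CC=C(O3)[C@@](C)(O[Si](CC)(CC)CC)C[C@@H]2O[Si](C)(C)C(C)(C)C)OC1=O.CC[NH+](CC)CC
A1 | alternative 1 | tert-butyl{(3S)-3-[(5S)-5-{[(4-methoxyphenyl)methoxy]methyl}-5-methyl-4,5-dihydrofuran-2-yl]-3-[(triethylsilyl)oxy]butoxy}dimethylsilane | COc1ccc(COC[C@]2(C)CC=C(O2)[C@@](C)(O[Si](CC)(CC)CC)CCO[Si](C)(C)C(C)(C)C)cc1
A2 | alternative 2 | (4S,6S,8E,10S)-ten-membered C3 ketone with ylidene butenolide, 4,10-bis-O-triethylsilyl, 6,13-bis-O-tert-butyldimethylsilyl | CC(C)(C)[Si](C)(C)OCC1=C2/C(=C\[C@](O[Si](CC)(CC)CC)(C)CCC(=O)[C@@](C)(O[Si](CC)(CC)CC)C[C@@H]2O[Si](C)(C)C(C)(C)C)OC1=O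
A3 | alternative 3 | (3R,4S,6S,10S)-5-hydroxybutenolide with C3 methyl ketal and saturated C1–C2, 6,13-diacetate, C8 hydroxyl epimer as drawn | CC(=O)OCC1=C2[C@](O)(C[C@]3(C)CC[C@@](OC)(O3)[C@@](C)(O)C[C@@H]2OC(C)=O)OC1=O
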